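**Retrosynthetic overview**
1. The depside ester between the ring A carbonyl and O4 of ring B is cut last, giving ring A acid 13 (phenol as benzyl ether, side-chain ketone as dioxolane) and benzyl olivetolate 5.
2. The route rests on ring B: its C1 carboxyl lies between the C2 hydroxyl and the C6 pentyl group, with the second oxygen at C4, which is the substitution pattern of a 2-carboxy-5-pentylcyclohexane-1,3-dione (4) two hydrogens below the arene.
3. Ring B is the only ring built: malonate carbon to enone β-carbon (C1–C6), then methyl ketone carbon to ester carbonyl (C2–C3), then dehydrogenation.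
4. Ring A comes intact from methyl orsellinate 6; its C6 methyl is extended to the 2-oxopentyl chain by lateral lithiation and acylation.
5. End game: esterification, ketal hydrolysis, hydrogenolysis of both benzyl groups.

Key step: step 1

Remark: the target is achiral; the stereocentres of 3 and 4 are transient, so racemic material is used and one enantiomer is drawn. N-Methoxy-N-methylbutanamide is treated as a purchasable reagent.

**Route**

Step 1
Reactants: 1 dibenzyl malonate; 2 (E)-non-3-en-2-one
Product: 4 benzyl trans-2-hydroxy-4-oxo-6-pentylcyclohex-2-ene-1-carboxylate (racemic; enol form of the 2,4-dione), via Michael adduct 3 (not isolated)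
Conditions: NaH (1.1 equiv), BnOH (0.2 equiv), THF, 0 °C to reflux; then cold 1 M HCl
Reagents that add atoms: none
Why: The sodium enolate of 1 adds as a soft, delocalised carbanion to C4 of enone 2 (Michael addition, ring B bond C1–C6) to give adduct 3; proton exchange, shuttled by benzyl alcohol, then forms the methyl ketone enolate, which attacks one benzyl ester carbonyl (Claisen/Dieckmann condensation, ring B bond C2–C3) and expels benzyloxide. The closest known reaction type is the malonate–alk-3-en-2-one Michael–Claisen annulation that gives 6-alkyl-2,4-dioxocyclohexanecarboxylates. The one ring closes in the 6-(enolendo)-exo-trig mode at the ester carbonyl. The C6 stereocentre is set without control in the conjugate addition (racemate) and the doubly activated C1 centre equilibrates under base to the trans diequatorial arrangement; both vanish in step 2. The step needs 1,4- over 1,2-addition, which the stabilised malonate nucleophile secures, and closure from the methyl side, which is secured because the internal enolate could only form a four-membered ring. The benzyloxide set free matches the ester, so no ester scrambling is possible, and deprotonation of the product β-diketone should pull the reversible sequence forward.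

Step 2
Reactants: 4 benzyl trans-2-hydroxy-4-oxo-6-pentylcyclohex-2-ene-1-carboxylate
Product: 5 benzyl 2,4-dihydroxy-6-pentylbenzoate (benzyl olivetolate)
Conditions: I2 (0.2 equiv), DMSO, 80 °C
Reagents that add atoms: none
Why: Iodine-catalysed oxidative aromatisation (dehydrogenation), in which iodination of the enolised dione, loss of HI and tautomerisation should give the resorcylate while DMSO reoxidises HI to I2; the benzyl ester is inert and both stereocentres of 4 are erased.

Step 3
Reactants: 6 methyl orsellinate (methyl 2,4-dihydroxy-6-methylbenzoate)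
Product: 7 methyl 2-hydroxy-4-methoxy-6-methylbenzoate
Conditions: MeI (1.05 equiv), K2CO3 (1.1 equiv), acetone, reflux
Reagents that add atoms: iodomethane, CI
Why: Williamson etherification, selective because the C4 hydroxyl para to the ester is the more acidic, unchelated phenol whereas the C2 hydroxyl is held in a hydrogen bond to the ester carbonyl.

Step 4
Reactants: 7 methyl 2-hydroxy-4-methoxy-6-methylbenzoate
Product: 8 methyl 2-(benzyloxy)-4-methoxy-6-methylbenzoate
Conditions: BnBr (1.2 equiv), K2CO3 (1.5 equiv), DMF, 60 °C
Reagents that add atoms: benzyl bromide, BrCc1ccccc1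
Why: Williamson etherification under more forcing conditions should benzylate the chelated C2 phenol, giving an ether that withstands amide base and hydroxide and falls off in the final hydrogenolysis.

Step 5
Reactants: 8 methyl 2-(benzyloxy)-4-methoxy-6-methylbenzoate
Product: 11 methyl 2-(benzyloxy)-4-methoxy-6-(2-oxopentyl)benzoate, via benzylic lithium species 9 (not isolated), via lithium hemiaminal chelate 10 (not isolated)
Conditions: LiN(iPr)2 (2.0 equiv), THF, −78 °C; N-methoxy-N-methylbutanamide (1.2 equiv), −78 °C; AcOH in THF, −78 °C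
Reagents that add atoms: N-methoxy-N-methylbutanamide, CCCC(=O)N(C)OC
Why: Lateral (benzylic) lithiation of an ortho-toluate followed by Weinreb amide acylation, in which the ester-conjugated anion 9 adds to the amide to give the chelated tetrahedral adduct 10 that should not collapse before the cold acidic quench, so over-addition and base-induced cyclisation of the ketone are avoided.

Step 6
Reactants: 11 methyl 2-(benzyloxy)-4-methoxy-6-(2-oxopentyl)benzoate
Product: 12 methyl 2-(benzyloxy)-4-methoxy-6-[(2-propyl-1,3-dioxolan-2-yl)methyl]benzoate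
Conditions: TMSOCH2CH2OTMS (2 equiv), TMSOTf (5 mol%), CH2Cl2, −78 to −20 °C; pyridine quench
Reagents that add atoms: 1,2-bis(trimethylsilyloxy)ethane, C[Si](C)(C)OCCO[Si](C)(C)C
Why: Noyori ketalisation should mask the ketone as a 1,3-dioxolane at low temperature without acid-promoted lactonisation onto the neighbouring ester, and the mask blocks isocoumarin formation when the acid is later activated.

Step 7
Reactants: 12 methyl 2-(benzyloxy)-4-methoxy-6-[(2-propyl-1,3-dioxolan-2-yl)methyl]benzoate
Product: 13 2-(benzyloxy)-4-methoxy-6-[(2-propyl-1,3-dioxolan-2-yl)methyl]benzoic acid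
Conditions: KOH (5 equiv), DMSO/H2O 4:1, 90 °C; then 0 °C, 1 M HCl to pH 4, immediate EtOAc extraction
Reagents that add atoms: potassium hydroxide, [K+].[OH-]
Why: Saponification of a di-ortho-substituted methyl benzoate needs the poorly solvated hydroxide of aqueous DMSO at elevated temperature, the dioxolane and both ethers are stable to base, and brief cold acidification should leave the ketal intact (13 is used without storage).

Step 8
Reactants: 13 2-(benzyloxy)-4-methoxy-6-[(2-propyl-1,3-dioxolan-2-yl)methyl]benzoic acid; 5 benzyl 2,4-dihydroxy-6-pentylbenzoate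
Product: 14 benzyl 4-{[2-(benzyloxy)-4-methoxy-6-[(2-propyl-1,3-dioxolan-2-yl)methyl]benzoyl]oxy}-2-hydroxy-6-pentylbenzoate
Conditions: DCC (1.2 equiv), DMAP (0.2 equiv), CH2Cl2, 0 °C to rt
Reagents that add atoms: none
Why: Steglich esterification, in which DMAP passes the carbodiimide-activated acyl group to the free C4 phenol of 5, the only reactive hydroxyl because the C2 phenol is hydrogen-bonded to and flanked by the benzyl ester, under neutral conditions that spare the dioxolane.

Step 9
Reactants: 14 the dioxolane-protected dibenzyl depside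
Product: 15 benzyl 4-{[2-(benzyloxy)-4-methoxy-6-(2-oxopentyl)benzoyl]oxy}-2-hydroxy-6-pentylbenzoate
Conditions: 1 M aq. HCl/THF 1:4, rt
Reagents that add atoms: water, O
Why: Acid-catalysed ketal hydrolysis in dilute aqueous acid at room temperature should free the side-chain ketone, while the aryl ester, benzyl ester and benzyl ether are stable to these conditions.

Step 10
Reactants: 15 benzyl 4-{[2-(benzyloxy)-4-methoxy-6-(2-oxopentyl)benzoyl]oxy}-2-hydroxy-6-pentylbenzoate
Product: 16 glomelliferic acid
Conditions: H2 (1 atm), 10% Pd/C, EtOAc, rt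
Reagents that add atoms: none
Why: Catalytic hydrogenolysis should cleave the benzyl ester and the aryl benzyl ether together at one atmosphere, conditions under which the saturated ketone, the depside ester and the arenes are not reduced.

**Compound list**
1 | dibenzyl malonate | O=C(CC(=O)OCc1ccccc1)OCc1ccccc1 | starting material
2 | (E)-non-3-en-2-one | CCCCC/C=C/C(C)=O | starting material
3 | dibenzyl 2-(2-oxononan-4-yl)malonate (racemic, formed as its sodium enolate) | CCCCC[C@H](CC(C)=O)C(C(=O)OCc1ccccc1)C(=O)OCc1ccccc1 | intermediate (not isolated)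
4 | benzyl trans-2-hydroxy-4-oxo-6-pentylcyclohex-2-ene-1-carboxylate (racemic) | CCCCC[C@@H]1CC(=O)C=C(O)[C@H]1C(=O)OCc1ccccc1 | intermediate
5 | benzyl 2,4-dihydroxy-6-pentylbenzoate | CCCCCc1cc(O)cc(O)c1C(=O)OCc1ccccc1 | intermediate
6 | methyl orsellinate | COC(=O)c1c(C)cc(O)cc1O | starting material
7 | methyl 2-hydroxy-4-methoxy-6-methylbenzoate | COC(=O)c1c(C)cc(OC)cc1O | intermediate
8 | methyl 2-(benzyloxy)-4-methoxy-6-methylbenzoate | COC(=O)c1c(C)cc(OC)cc1OCc1ccccc1 | intermediate
9 | [3-(benzyloxy)-5-methoxy-2-(methoxycarbonyl)benzyl]lithium | [Li]Cc1cc(OC)cc(OCc2ccccc2)c1C(=O)OC | intermediate (not isolated)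
10 | lithium 1-[3-(benzyloxy)-5-methoxy-2-(methoxycarbonyl)phenyl]-2-[methoxy(methyl)amino]pentan-2-olate | CCCC(O[Li])(Cc1cc(OC)cc(OCc2ccccc2)c1C(=O)OC)N(C)OC | intermediate (not isolated)
11 | methyl 2-(benzyloxy)-4-methoxy-6-(2-oxopentyl)benzoate | CCCC(=O)Cc1cc(OC)cc(OCc2ccccc2)c1C(=O)OC | intermediate
12 | methyl 2-(benzyloxy)-4-methoxy-6-[(2-propyl-1,3-dioxolan-2-yl)methyl]benzoate | CCCC1(Cc2cc(OC)cc(OCc3ccccc3)c2C(=O)OC)OCCO1 | intermediate
13 | 2-(benzyloxy)-4-methoxy-6-[(2-propyl-1,3-dioxolan-2-yl)methyl]benzoic acid | CCCC1(Cc2cc(OC)cc(OCc3ccccc3)c2C(=O)O)OCCO1 | intermediate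
14 | benzyl 4-{[2-(benzyloxy)-4-methoxy-6-[(2-propyl-1,3-dioxolan-2-yl)methyl]benzoyl]oxy}-2-hydroxy-6-pentylbenzoate | CCCCCc1cc(OC(=O)c2c(OCc3ccccc3)cc(OC)cc2CC2(CCC)OCCO2)cc(O)c1C(=O)OCc1ccccc1 | intermediate
15 | benzyl 4-{[2-(benzyloxy)-4-methoxy-6-(2-oxopentyl)benzoyl]oxy}-2-hydroxy-6-pentylbenzoate | CCCCCc1cc(OC(=O)c2c(OCc3ccccc3)cc(OC)cc2CC(=O)CCC)cc(O)c1C(=O)OCc1ccccc1 | intermediate
16 | glomelliferic acid, 2-hydroxy-4-{[2-hydroxy-4-methoxy-6-(2-oxopentyl)benzoyl]oxy}-6-pentylbenzoic acid | CCCCCc1cc(OC(=O)c2c(O)cc(OC)cc2CC(=O)CCC)cc(O)c1C(=O)O | target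

**Step count**
Total: 10 steps. Longest linear sequence: 8 steps (6 to 16, steps 3 to 10); the ring B branch (steps 1 and 2) joins at step 8.

**Steps most likely to fail**

1. Step 9 (ketal hydrolysis). The depside carbonyl oxygen may capture the oxocarbenium ion formed when the dioxolane opens, and collapse of the resulting cyclic species can expel the ring B phenol, so the ester link is lost by lactonisation. The fallback sets out from ketone 11 and uses a ketal that is removed by hydrogenolysis instead of acid. Ketone 11 would be ketalised with the bis-trimethylsilyl ether of 1,2-benzenedimethanol (cat. TMSOTf, CH2Cl2, −78 to −20 °C) to methyl 2-(benzyloxy)-4-methoxy-6-[(3-propyl-1,5-dihydro-3H-2,4-benzodioxepin-3-yl)methyl]benzoate F1. KOH in aqueous DMSO would give 2-(benzyloxy)-4-methoxy-6-[(3-propyl-1,5-dihydro-3H-2,4-benzodioxepin-3-yl)methyl]benzoic acid F2. DCC/DMAP coupling with 5 would give benzyl 4-{[2-(benzyloxy)-4-methoxy-6-[(3-propyl-1,5-dihydro-3H-2,4-benzodioxepin-3-yl)methyl]benzoyl]oxy}-2-hydroxy-6-pentylbenzoate F3. H2 over Pd/C in EtOAc should then cleave the benzyl ester, the benzyl ether and a benzylic C–O bond of the ketal (the hemiketal collapses to the ketone) in one neutral operation, coming back to the route at target 16.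

2. Step 5 (lateral acylation). The lithiated toluate may self-condense with unlithiated ester, and early collapse of the tetrahedral adduct would let the ketone enolate cyclise onto the ester. The fallback sets out from 8 and replaces acylation by aldehyde addition and later oxidation. The anion of 8 would be trapped with butanal at −78 °C, and on warming the alkoxide lactonises to racemic 8-(benzyloxy)-6-methoxy-3-propyl-3,4-dihydro-1H-isochromen-1-one F4. KOH in aqueous THF would open the lactone to potassium 2-(benzyloxy)-6-(2-hydroxypentyl)-4-methoxybenzoate F5. The dried salt would be alkylated with MeI in DMF to methyl 2-(benzyloxy)-6-(2-hydroxypentyl)-4-methoxybenzoate F6, which is oxidised at once with Dess–Martin periodinane (NaHCO3, CH2Cl2), coming back to the route at ketone 11.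

3. Step 2 (aromatisation). The electron-rich resorcinol ring may be iodinated as it forms, which consumes the catalytic iodine and stalls the dehydrogenation. The fallback sets out from 4 and uses a halogen-free hydride abstraction. Exhaustive O-silylation of 4 (TMSCl, Et3N, THF) would give racemic benzyl 6-pentyl-2,4-bis(trimethylsilyloxy)cyclohexa-1,3-diene-1-carboxylate F7. DDQ in benzene at rt should aromatise it to benzyl 6-pentyl-2,4-bis(trimethylsilyloxy)benzoate F8. Dilute HCl in aqueous THF would remove both silyl groups, coming back to the route at 5.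

**Further compounds**
F1 | step 9 | methyl 2-(benzyloxy)-4-methoxy-6-[(3-propyl-1,5-dihydro-3H-2,4-benzodioxepin-3-yl)methyl]benzoate | CCCC1(Cc2cc(OC)cc(OCc3ccccc3)c2C(=O)OC)OCc2ccccc2CO1
F2 | step 9 | 2-(benzyloxy)-4-methoxy-6-[(3-propyl-1,5-dihydro-3H-2,4-benzodioxepin-3-yl)methyl]benzoic acid | CCCC1(Cc2cc(OC)cc(OCc3ccccc3)c2C(=O)O)OCc2ccccc2CO1
F3 | step 9 | benzyl 4-{[2-(benzyloxy)-4-methoxy-6-[(3-propyl-1,5-dihydro-3H-2,4-benzodioxepin-3-yl)methyl]benzoyl]oxy}-2-hydroxy-6-pentylbenzoate | CCCCCc1cc(OC(=O)c2c(OCc3ccccc3)cc(OC)cc2CC2(CCC)OCc3ccccc3CO2)cc(O)c1C(=O)OCc1ccccc1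
F4 | step 5 | 8-(benzyloxy)-6-methoxy-3-propyl-3,4-dihydro-1H-isochromen-1-one (racemic) | CCC[C@H]1Cc2cc(OC)cc(OCc3ccccc3)c2C(=O)O1
F5 | step 5 | potassium 2-(benzyloxy)-6-(2-hydroxypentyl)-4-methoxybenzoate (racemic) | CCC[C@H](O)Cc1cc(OC)cc(OCc2ccccc2)c1C(=O)[O-].[K+]
F6 | step 5 | methyl 2-(benzyloxy)-6-(2-hydroxypentyl)-4-methoxybenzoate (racemic) | CCC[C@H](O)Cc1cc(OC)cc(OCc2ccccc2)c1C(=O)OC
F7 | step 2 | benzyl 6-pentyl-2,4-bis(trimethylsilyloxy)cyclohexa-1,3-diene-1-carboxylate (racemic) | CCCCC[C@@H]1CC(O[Si](C)(C)C)=CC(O[Si](C)(C)C)=C1C(=O)OCc1ccccc1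
F8 | step 2 | benzyl 6-pentyl-2,4-bis(trimethylsilyloxy)benzoate | CCCCCc1cc(O[Si](C)(C)C)cc(O[Si](C)(C)C)c1C(=O)OCc1ccccc1
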